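**Retrosynthetic overview** (solandelactone numbering, C1 = lactone carbonyl)
1. The last bond formed is C14–O: palladium-catalysed syn-1,4 (SN2′) addition of water to an (11S,12S)-trans vinyl epoxide relays the C12 configuration to C14 and keeps the C11–O bond.
2. The vinyl epoxide (third ring, transient) comes from the C1–C11 cyclopropyl-lactone aldehyde and a C12–C22 chiral allylic sulfonium ylide.
3. The eight-membered lactone (second ring) is closed by ring-closing metathesis of a homoallyl pent-4-enoate.
4. The cyclopropane (first ring) comes from a hydroxyl-directed Simmons–Smith reaction of an allylic alcohol made by catalytic asymmetric allylboration of fumaraldehyde mono(dimethyl acetal).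
5. The C12–C22 dienol comes from carbocupration of acetylene followed by SN2′ opening of vinyloxirane.

Assumption: (R)-TRIP is taken to give the (R)-homoallylic alcohol (re-face attack) and the (1S,4S,5S)-isothiocineole ylide to give the (S,S)-trans epoxide; if either sense is the opposite, the antipodal catalyst or sulfide (both available) is used with no other change.

Step 1
Reactants: 1 (E)-4,4-dimethoxybut-2-enal (fumaraldehyde mono(dimethyl acetal)); 2 allylboronic acid pinacol ester
Product: 4 (2E,4R)-1,1-dimethoxyhepta-2,6-dien-4-ol, via O-pinacolboryl ether 3 (not isolated)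
Conditions: (R)-TRIP [(R)-3,3′-bis(2,4,6-triisopropylphenyl)-1,1′-binaphthyl-2,2′-diyl hydrogen phosphate] (5 mol %), toluene, −30 °C; aq. NaHCO3
Reagents that add atoms: none
Why: Chiral-phosphoric-acid-catalysed allylboration through a chair six-membered transition state adds the allyl group 1,2 to the enal on the face left open by the catalyst, setting C7 as R, and the acetal survives the anhydrous, weakly acidic medium.

Step 2
Reactants: 4 (2E,4R)-1,1-dimethoxyhepta-2,6-dien-4-ol
Product: 5 (1R)-1-[(1R,2R)-2-(dimethoxymethyl)cyclopropyl]but-3-en-1-ol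
Conditions: Et2Zn (2.5 equiv), CH2I2 (2.5 equiv), CH2Cl2, −15 → 0 °C; aq. NH4Cl
Reagents that add atoms: diiodomethane ICI
Why: Hydroxyl-directed Simmons–Smith (Furukawa) cyclopropanation: the zinc alkoxide delivers CH2 to the alkene face syn to oxygen in the conformer with the carbinol H eclipsing the alkene, giving the syn product (C8 and C10 both R), and the directed allylic alkene reacts far faster than the terminal one.

Step 3
Reactants: 5 (1R)-1-[(1R,2R)-2-(dimethoxymethyl)cyclopropyl]but-3-en-1-ol; 6 pent-4-enoyl chloride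
Product: 7 (1R)-1-[(1R,2R)-2-(dimethoxymethyl)cyclopropyl]but-3-en-1-yl pent-4-enoate
Conditions: Et3N, DMAP (10 mol %), CH2Cl2, 0 → 23 °C
Reagents that add atoms: none
Why: DMAP-catalysed acylation of the secondary alcohol (nucleophilic acyl substitution) under basic conditions that leave the acetal and all stereocentres untouched.

Step 4
Reactants: 7 (1R)-1-[(1R,2R)-2-(dimethoxymethyl)cyclopropyl]but-3-en-1-yl pent-4-enoate
Product: 8 (5Z,8R)-8-[(1R,2R)-2-(dimethoxymethyl)cyclopropyl]-3,4,7,8-tetrahydro-2H-oxocin-2-one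
Conditions: second-generation Grubbs catalyst RuCl2(=CHPh)(PCy3)(H2IMes) (10 mol %), CH2Cl2 (1 mM), 40 °C
Reagents that add atoms: none
Why: Ring-closing metathesis at high dilution closes the eight-membered lactone with loss of ethylene; the ring size enforces the Z alkene, the α-branched carbinol favours the folded ester rotamer, and no stereocentre is touched.

Step 5
Reactants: 8 (5Z,8R)-8-[(1R,2R)-2-(dimethoxymethyl)cyclopropyl]-3,4,7,8-tetrahydro-2H-oxocin-2-one
Product: 9 (1R,2R)-2-[(2R,4Z)-8-oxo-3,6,7,8-tetrahydro-2H-oxocin-2-yl]cyclopropane-1-carbaldehyde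
Conditions: Amberlyst-15, acetone/H2O (20:1), 23 °C
Reagents that add atoms: water O
Why: Acid-catalysed acetal hydrolysis through the cyclopropyl-stabilised oxocarbenium ion unmasks the aldehyde under conditions too mild to open the lactone or epimerise C10.

Step 6
Reactants: 10 pentylmagnesium bromide; 11 acetylene; 12 2-vinyloxirane (racemic butadiene monoepoxide)
Product: 15 (2E,5Z)-undeca-2,5-dien-1-ol, via pentylcopper·MgBr2 13 (not isolated), via (Z)-hept-1-enylcopper·MgBr2 14 (not isolated)
Conditions: CuBr·SMe2 (1.0 equiv), Et2O/Me2S, −40 °C; HC≡CH, −25 °C; then 12, THF, −40 → 0 °C; aq. NH4Cl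
Reagents that add atoms: none
Why: Normant carbocupration of acetylene is a syn addition that fixes the Z alkene, and the alkenylcopper then opens the vinyl epoxide in an anti SN2′ (1,4) sense to give the E allylic alcohol (the minor 2Z isomer is removed on AgNO3-impregnated silica); no stereocentre is formed.

Step 7
Reactants: 15 (2E,5Z)-undeca-2,5-dien-1-ol
Product: 16 (2E,5Z)-1-bromoundeca-2,5-diene
Conditions: CBr4, PPh3, CH2Cl2, −20 → 0 °C
Reagents that add atoms: carbon tetrabromide BrC(Br)(Br)Br
Why: Appel reaction (SN2 displacement of the alkoxyphosphonium by bromide) converts the primary allylic alcohol to the bromide at low temperature without allylic transposition or alkene isomerisation.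

Step 8
Reactants: 16 (2E,5Z)-1-bromoundeca-2,5-diene; 17 (1S,4S,5S)-isothiocineole [(1S,4S,5S)-4,7,7-trimethyl-6-thiabicyclo[3.2.1]octane]
Product: 18 (1S,4S,5S)-4,7,7-trimethyl-6-[(2E,5Z)-undeca-2,5-dien-1-yl]-6-thiabicyclo[3.2.1]octan-6-ium tetrafluoroborate (S-alkyl group exo)
Conditions: NaBF4 (5 equiv), CH2Cl2/H2O (1:1), 23 °C, 48 h
Reagents that add atoms: sodium tetrafluoroborate [Na+].F[B-](F)(F)F
Why: SN2 S-alkylation of the chiral sulfide by the allylic bromide on its less hindered exo lone pair, driven by exchange to the non-nucleophilic tetrafluoroborate, gives a single sulfonium diastereomer.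

Step 9
Reactants: 18 sulfonium tetrafluoroborate (1.3 equiv); 9 (1R,2R)-2-[(2R,4Z)-8-oxo-3,6,7,8-tetrahydro-2H-oxocin-2-yl]cyclopropane-1-carbaldehyde
Product: 20 (5Z,8R)-8-{(1R,2R)-2-[(2S,3S)-3-[(1E,4Z)-deca-1,4-dien-1-yl]oxiran-2-yl]cyclopropyl}-3,4,7,8-tetrahydro-2H-oxocin-2-one, via allylic sulfonium ylide 19 (not isolated)
Conditions: KN(SiMe3)2 (1.25 equiv), THF, −78 °C; then 9, −78 → −40 °C
Reagents that add atoms: none
Why: Corey–Chaykovsky-type sulfur-ylide epoxidation: the chiral sulfonium ylide adds to the aldehyde through its unshielded face and reversible betaine formation funnels the reaction through the anti betaine to the trans epoxide, so C12 is set S by the sulfide and C11 S by the trans requirement, while the non-nucleophilic base at low temperature spares the lactone.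

Step 10
Reactants: 20 (5Z,8R)-8-{(1R,2R)-2-[(2S,3S)-3-[(1E,4Z)-deca-1,4-dien-1-yl]oxiran-2-yl]cyclopropyl}-3,4,7,8-tetrahydro-2H-oxocin-2-one
Product: 21 (5Z,8R)-8-{(1R,2R)-2-[(1R,2E,4S,6Z)-1,4-dihydroxydodeca-2,6-dien-1-yl]cyclopropyl}-3,4,7,8-tetrahydro-2H-oxocin-2-one
Conditions: Pd2(dba)3·CHCl3 (2.5 mol %), PPh3 (10 mol %), H2O (20 equiv), CO2 (1 atm), THF, 0 → 23 °C
Reagents that add atoms: water O
Why: Proposed new method: zerovalent palladium ionises the allylic C12–O bond of the vinyl epoxide with inversion to a syn,syn-η3-allyl complex whose C11 alkoxide is protonated or reversibly held as the hydrogencarbonate/1,2-cyclic carbonate by CO2, and bicarbonate (then losing CO2) or water attacks the distal, less hindered and inductively less deactivated C14 terminus anti to palladium, so the double inversion transfers the C12 configuration to C14 (S), gives the E alkene and leaves the C11–O bond (R in the diol) untouched; the closest known reaction types are the palladium-catalysed 1,4-addition of carboxylic acids to vinyl epoxides and the decarboxylative hydration of vinyl cyclic carbonates, neither shown for stereospecific 1,4-hydration of an acyclic internal vinyl epoxide.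

**Compound list**
1 | (E)-4,4-dimethoxybut-2-enal | COC(OC)/C=C/C=O | starting material
2 | allylboronic acid pinacol ester | C=CCB1OC(C)(C)C(C)(C)O1 | starting material
3 | 2-{[(2E,4R)-1,1-dimethoxyhepta-2,6-dien-4-yl]oxy}-4,4,5,5-tetramethyl-1,3,2-dioxaborolane | C=CC[C@@H](OB1OC(C)(C)C(C)(C)O1)/C=C/C(OC)OC | intermediate
4 | (2E,4R)-1,1-dimethoxyhepta-2,6-dien-4-ol | C=CC[C@@H](O)/C=C/C(OC)OC | intermediate
5 | (1R)-1-[(1R,2R)-2-(dimethoxymethyl)cyclopropyl]but-3-en-1-ol | COC(OC)[C@@H]1C[C@H]1[C@H](O)CC=C | intermediate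
6 | pent-4-enoyl chloride | C=CCCC(=O)Cl | starting material
7 | (1R)-1-[(1R,2R)-2-(dimethoxymethyl)cyclopropyl]but-3-en-1-yl pent-4-enoate | COC(OC)[C@@H]1C[C@H]1[C@@H](CC=C)OC(=O)CCC=C | intermediate
8 | (5Z,8R)-8-[(1R,2R)-2-(dimethoxymethyl)cyclopropyl]-3,4,7,8-tetrahydro-2H-oxocin-2-one | COC(OC)[C@@H]1C[C@H]1[C@H]1C/C=C\CCC(=O)O1 | intermediate
9 | (1R,2R)-2-[(2R,4Z)-8-oxo-3,6,7,8-tetrahydro-2H-oxocin-2-yl]cyclopropane-1-carbaldehyde | O=C[C@@H]1C[C@H]1[C@H]1C/C=C\CCC(=O)O1 | intermediate
10 | pentylmagnesium bromide | CCCCC[Mg]Br | starting material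
11 | acetylene | C#C | starting material
12 | 2-vinyloxirane (racemic) | C=CC1CO1 | starting material
13 | pentylcopper·MgBr2 | CCCCC[Cu].[Mg+2].[Br-].[Br-] | intermediate
14 | (Z)-hept-1-en-1-ylcopper·MgBr2 | CCCCC/C=C\[Cu].[Mg+2].[Br-].[Br-] | intermediate
15 | (2E,5Z)-undeca-2,5-dien-1-ol | CCCCC/C=C\C/C=C/CO | intermediate
16 | (2E,5Z)-1-bromoundeca-2,5-diene | CCCCC/C=C\C/C=C/CBr | intermediate
17 | (1S,4S,5S)-isothiocineole | C[C@H]1CC[C@H]2C[C@@H]1SC2(C)C | starting material
18 | (1S,4S,5S)-4,7,7-trimethyl-6-[(2E,5Z)-undeca-2,5-dien-1-yl]-6-thiabicyclo[3.2.1]octan-6-ium tetrafluoroborate | CCCCC/C=C\C/C=C/C[S@@+]1C(C)(C)[C@H]2CC[C@H](C)[C@@H]1C2.F[B-](F)(F)F | intermediate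
19 | sulfonium ylide of 18 (ylide carbon = C12) | CCCCC/C=C\C/C=C/[CH-][S@@+]1C(C)(C)[C@H]2CC[C@H](C)[C@@H]1C2 | intermediate
20 | (5Z,8R)-8-{(1R,2R)-2-[(2S,3S)-3-[(1E,4Z)-deca-1,4-dien-1-yl]oxiran-2-yl]cyclopropyl}-3,4,7,8-tetrahydro-2H-oxocin-2-one | CCCCC/C=C\C/C=C/[C@@H]1O[C@H]1[C@@H]1C[C@H]1[C@H]1C/C=C\CCC(=O)O1 | intermediate
21 | (5Z,8R)-8-{(1R,2R)-2-[(1R,2E,4S,6Z)-1,4-dihydroxydodeca-2,6-dien-1-yl]cyclopropyl}-3,4,7,8-tetrahydro-2H-oxocin-2-one | CCCCC/C=C\C[C@H](O)/C=C/[C@@H](O)[C@@H]1C[C@H]1[C@H]1C/C=C\CCC(=O)O1 | target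

**Step count:** 10 steps in total. The longest linear sequence is 7 steps (steps 1–5, 9, 10); the side chain (steps 6–8) joins at step 9.

**Steps most likely to fail**

Step 10 (the proposed new hydration). It can leak to the 1,2-diol, to a Z alkene through an oxygen-chelated η1-allyl, or to a conjugated triene by elimination at the doubly allylic C15. The fallback sets out from 20 and uses the known palladium-catalysed 1,4-addition of a carboxylic acid, then removes the acyl group. Pd(PPh3)4 (5 mol %) and chloroacetic acid (1.5 equiv) in THF at 0 °C give, by the same double inversion, the 14-O-(chloroacetyl) derivative of the target, F5. Thiourea and NaHCO3 in EtOH at 40 °C then cleave the chloroacetate without touching the lactone, and the route is rejoined at 21.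

Step 9 (ylide epoxidation). The risks are a modest trans:cis ratio with an aliphatic aldehyde (a cis epoxide would lead to the C11 epimer) and the uncertain sense of induction stated above. The fallback sets out from bromide 16 and aldehyde 9. Tributylphosphine in MeCN gives tributyl[(2E,5Z)-undeca-2,5-dien-1-yl]phosphonium bromide F3. Deprotonation with LiN(SiMe3)2 (THF, −78 °C) and E-selective Wittig olefination of 9 gives (5Z,8R)-8-{(1R,2S)-2-[(1E,3E,6Z)-dodeca-1,3,6-trien-1-yl]cyclopropyl}-3,4,7,8-tetrahydro-2H-oxocin-2-one F4. Shi asymmetric epoxidation with the enantiomer of the fructose-derived ketone (KHSO5 as Oxone, K2CO3, MeCN/dimethoxymethane/aqueous buffer, 0 °C) is expected to attack the electron-rich cyclopropyl-substituted E alkene of the diene, with the cis alkenes reacting more slowly, and returns to the route at 20.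

Step 4 (ring-closing metathesis). Eight-membered lactones often give oligomers instead of the ring. The fallback sets out from alcohol 5 and closes the ring through the acyl C–O bond. Z-selective cross-metathesis of 5 with methyl pent-4-enoate (3 equiv) uses the cyclometalated ruthenium catalyst Ru(NO3)(=CH-C6H4-2-OiPr)(C,C-chelating N-adamantyl-N′-(2,6-diisopropylphenyl)imidazolin-2-ylidene) in THF at 35 °C. It gives methyl (4Z,7R)-7-[(1R,2R)-2-(dimethoxymethyl)cyclopropyl]-7-hydroxyhept-4-enoate F1. Saponification (LiOH, THF/H2O, acidified only to pH 5) gives (4Z,7R)-7-[(1R,2R)-2-(dimethoxymethyl)cyclopropyl]-7-hydroxyhept-4-enoic acid F2. Yamaguchi macrolactonisation (2,4,6-trichlorobenzoyl chloride, Et3N, THF; then DMAP, toluene, 80 °C, 2 mM) returns to the route at 8.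

**Further compounds**
F1 | step 4 | methyl (4Z,7R)-7-[(1R,2R)-2-(dimethoxymethyl)cyclopropyl]-7-hydroxyhept-4-enoate | COC(OC)[C@@H]1C[C@H]1[C@H](O)C/C=C\CCC(=O)OC
F2 | step 4 | (4Z,7R)-7-[(1R,2R)-2-(dimethoxymethyl)cyclopropyl]-7-hydroxyhept-4-enoic acid | COC(OC)[C@@H]1C[C@H]1[C@H](O)C/C=C\CCC(=O)O
F3 | step 9 | tributyl[(2E,5Z)-undeca-2,5-dien-1-yl]phosphonium bromide | CCCCC/C=C\C/C=C/C[P+](CCCC)(CCCC)CCCC.[Br-]
F4 | step 9 | (5Z,8R)-8-{(1R,2S)-2-[(1E,3E,6Z)-dodeca-1,3,6-trien-1-yl]cyclopropyl}-3,4,7,8-tetrahydro-2H-oxocin-2-one | CCCCC/C=C\C/C=C/C=C/[C@@H]1C[C@H]1[C@H]1C/C=C\CCC(=O)O1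
F5 | step 10 | 14-O-(chloroacetyl) derivative of the target | CCCCC/C=C\C[C@H](OC(=O)CCl)/C=C/[C@@H](O)[C@@H]1C[C@H]1[C@H]1C/C=C\CCC(=O)O1
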